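The runs come from a simulation with constants of no real substance; noise was put on by code.

| setting | violet | blue | flask |
|---|---|---|---|
| starting material | 0.25 M | 0.38 M | 0.50 M |
| gas phase | 180 mM (held) | 180 mM (held) | 180 mM (held) |
| remark | run made earlier | run made earlier |  |
| time |  |  | 5.0 h |

| run | time / h | target / % | idle adduct / % |
|---|---|---|---|
| violet | 0.417 | 0.8 | 0 |
| violet | 0.667 | 1.9 | 0 |
| violet | 1.00 | 2.1 | 0.7 |
| violet | 1.33 | 3.7 | 0.6 |
| violet | 2.00 | 5.6 | 0.8 |
| violet | 3.00 | 8.1 | 1.5 |
| violet | 5.00 | 12.9 | 3.0 |
| blue | 0.250 | 0.5 | 0.3 |
| blue | 0.833 | 1.9 | 0.7 |
| blue | 1.33 | 3.0 | 0.4 |
| blue | 2.00 | 4.8 | 0.9 |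
| blue | 3.00 | 7.9 | 1.1 |
| blue | 4.00 | 10.2 | 1.8 |
| blue | 5.00 | 12.0 | 1.9 |

(each reading ± 0.3 percentage points)

- for target the idle adduct is counted in
- at the start none of the gas is dissolved
- reactions considered so far: target <-> isomer of the product; dissolved gas + target <-> idle adduct; gas phase <-> dissolved gas; starting material + dissolved gas -> target

- how much target and idle adduct together there is at 5.0 h, in percent of the starting material charged
- concentration of dissolved gas in solution at 80 min, in percent of saturation
- the change that raises the amount of target and idle adduct together at 5.0 h, in percent of the starting material charged most ("none" if none brings more than 2 percentage points) (birch / maple / none)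
- amount of target and idle adduct together at 5.0 h, in percent of the starting material charged, after maple

- birch: doubling the transfer coefficient of the gas phase, all else as stated
- maple: doubling the saturation concentration of gas phase, all else as stated

1. Begin with the easy step: the target column already counts the idle adduct, so the amount asked for is that column with nothing added, and your two amounts are its readings at 5.00 h, 12.9% in the violet run and 12.0% in the blue run.

2. Put the zero of your scale where the percent Y does not depend on the charge S, the pseudo-first-order case in which the dissolved gas stands at the same level whatever you charge, and put the other end where a fixed supply of gas is shared out, so that Y falls as 1/S; between these ends you write Y ∝ S^(−n).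

3. From violet to blue the charge rises by a factor of 1.52 while Y falls by a factor of 1.08, so you read the gas-demand exponent n = 0.173, the logarithm of the yield ratio divided by the logarithm of the charge ratio, through a scatter of 0.3 percentage points on each reading, and it lies nearer the zero than the other end.

4. Carrying n from the blue run to the flask's 0.50 M, you multiply the blue reading by (blue charge/flask charge)^n and commit to 11.4%.

The forecast differs from your figure, giving 13.5%, with dissolved gas at 95% of saturation at 80 min, maple as the best change and 25% after maple, and it argues that “the gas dissolves within about 0.2 h, so the solution stays near saturation”.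

The flask gives 11.4%, dissolved gas at 44.5% of saturation at 80 min, maple as the best change with a gain of 10 points against 3.4 points for birch, and 21.7% after maple.

    target ⇌ isomer of the product (K = 2.70, k = 2.30 h⁻¹)
    dissolved gas + target ⇌ idle adduct, settled at all times (K = 2.10 L mol⁻¹)
    gas phase ⇌ dissolved gas, rate k3*(csat - [dissolved gas]) (kL = 0.620 h⁻¹)
    starting material + dissolved gas → target (k = 0.820 L mol⁻¹ h⁻¹)

Take the neighbouring flask, the same charge read at 80 min, and multiply the blue reading at that time, 3.0%, by the same factor with the same n, which gives you 2.86%. That neighbouring flask holds 2.85% of target with the idle adduct counted in, and 94.8% of its starting material is still there. Its dissolved gas stands at 0.0801 M, which is 44.5% of saturation.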